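**Plan**

- Retrosynthesis: the C4 ketone is taken back to a silyl-protected cis-carbinol. Ring B (4-hydroxy-2-methoxyphenyl) is then cut at C1'–C2', C3'–C4' and C4'–C5', leaving a diazo vinyl ketone on C3 and methoxyacetylene.
- The two-carbon chain on C3 is traced to an intramolecular Stetter closure (C3–C4 bond) of a salicylaldehyde 4-oxycrotonate. Ring A comes from 4,6-dibromoresorcinol by two successive Br/Li exchanges (geranyl, then formyl).
- Forward order: ring A is dressed first, the pyranone ring closes second, ring B is grown last on C3, and the C4 oxidation level is restored at the end.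
- Stereochemistry: C3 (S) is set by the chiral triazolylidene catalyst of the Stetter closure. C4 is a temporary cis-carbinol that keeps C3 non-enolisable until the final oxidation. The E-alkene is bought with geranyl bromide.

Key step: step 14

Remarks on the chemistry:
- Abbreviations: Ger = (2E)-3,7-dimethylocta-2,6-dien-1-yl; MOM = methoxymethyl; TIPS = triisopropylsilyl; TES = triethylsilyl; Chr = (3S,4S)-6-Ger-4-(triethylsilyloxy)-7-(triisopropylsilyloxy)chroman-3-yl with the C3 and C4 substituents cis. Chroman numbering is used; primed numbers refer to ring B.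
- Assumption: the antipode of the triazolium precatalyst in step 7 is the one whose carbene delivers the 3S ketone. Both antipodes are available from the two enantiomers of cis-1-amino-2-indanol, so the sense of induction can be matched.
- Assumption: methoxyacetylene is too volatile and labile to stock and is prepared fresh (step 13).

**Route**

Step 1
Reactants: 1 4,6-dibromoresorcinol
Product: 2 1,5-dibromo-2,4-bis(methoxymethoxy)benzene
Conditions: NaH, MOMCl, DMF, 0 °C → rt
Reagents that add atoms: chloromethyl methyl ether, COCCl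
Why: Williamson etherification of both phenoxides should give acetal ethers that survive and assist the later bromine–lithium exchanges.

Step 2
Reactants: 2 1,5-dibromo-2,4-bis(methoxymethoxy)benzene; 3 geranyl bromide
Product: 5 1-bromo-5-Ger-2,4-bis(methoxymethoxy)benzene, via aryllithium 4 (not isolated)
Conditions: n-BuLi (1.0 equiv), THF, −78 °C; CuBr·SMe2; 3, −78 → 0 °C
Reagents that add atoms: none
Why: A single bromine–lithium exchange (a second exchange on the aryl anion is much slower) followed by copper-mediated SN2 allylation of the primary allylic bromide should give the linear arene with the E-alkene intact.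

Step 3
Reactants: 5 1-bromo-5-Ger-2,4-bis(methoxymethoxy)benzene
Product: 7 5-Ger-2,4-bis(methoxymethoxy)benzaldehyde, via aryllithium 6 (not isolated)
Conditions: n-BuLi, THF, −78 °C; DMF; aq. NH4Cl
Reagents that add atoms: N,N-dimethylformamide, CN(C)C=O
Why: Bromine–lithium exchange and Bouveault formylation place the aldehyde on the carbon that becomes C4, ortho to the oxygen that becomes O1.

Step 4
Reactants: 7 5-Ger-2,4-bis(methoxymethoxy)benzaldehyde
Product: 8 5-Ger-2,4-dihydroxybenzaldehyde
Conditions: 3 M aq. HCl, MeOH, 40 °C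
Reagents that add atoms: none
Why: Acid-catalysed acetal exchange with methanol should free both phenols under conditions mild enough for the trisubstituted alkenes.

Step 5
Reactants: 8 5-Ger-2,4-dihydroxybenzaldehyde
Product: 9 5-Ger-2-hydroxy-4-(triisopropylsilyloxy)benzaldehyde
Conditions: TIPSCl (1.05 equiv), imidazole, CH2Cl2, 0 °C
Reagents that add atoms: chlorotriisopropylsilane, CC(C)[Si](Cl)(C(C)C)C(C)C
Why: Selective silylation is expected at the more acidic, unchelated 4-OH, because the 2-OH is tied up in a hydrogen bond to the aldehyde (known selectivity of 2,4-dihydroxybenzaldehydes).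

Step 6
Reactants: 9 5-Ger-2-hydroxy-4-(triisopropylsilyloxy)benzaldehyde; 10 methyl (2E)-4-bromobut-2-enoate
Product: 11 methyl (2E)-4-[2-formyl-4-Ger-5-(triisopropylsilyloxy)phenoxy]but-2-enoate
Conditions: K2CO3, acetone, rt → 50 °C
Reagents that add atoms: none
Why: Williamson etherification of the remaining phenol at the primary allylic bromide should install the tethered Michael acceptor, with the hindered aryl silyl ether tolerating carbonate in an aprotic solvent.

Step 7
Reactants: 11 methyl (2E)-4-[2-formyl-4-Ger-5-(triisopropylsilyloxy)phenoxy]but-2-enoate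
Product: 12 methyl 2-[(3S)-6-Ger-4-oxo-7-(triisopropylsilyloxy)chroman-3-yl]acetate
Conditions: 2-(pentafluorophenyl)-5a,10b-dihydro-4H,6H-indeno[2,1-b][1,2,4]triazolo[4,3-d][1,4]oxazin-2-ium tetrafluoroborate (single enantiomer, 10 mol%), KN(SiMe3)2 (10 mol%), toluene, rt
Reagents that add atoms: none
Why: Asymmetric intramolecular Stetter reaction in which the carbene-bound acyl anion equivalent adds 6-exo-trig to the β-carbon of the enoate; the chiral triazolylidene selects the enoate face and thereby sets C3 as S.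

Step 8
Reactants: 12 methyl 2-[(3S)-6-Ger-4-oxo-7-(triisopropylsilyloxy)chroman-3-yl]acetate
Product: 14 (3aS,9bS)-8-Ger-7-(triisopropylsilyloxy)-3,3a,4,9b-tetrahydro-2H-furo[3,2-c]chromen-2-one, via lithium alkoxide 13 (not isolated)
Conditions: LiBH(s-Bu)3 (1.1 equiv), THF, −78 °C → rt; aq. NH4Cl
Reagents that add atoms: none
Why: The bulky hydride should attack anti to the pseudo-equatorial C3 substituent (as with 2-substituted cyclohexanones) to give the cis alkoxide, which lactonises onto the neighbouring ester; C4 is thus set by substrate control.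

Step 9
Reactants: 14 (3aS,9bS)-8-Ger-7-(triisopropylsilyloxy)-3,3a,4,9b-tetrahydro-2H-furo[3,2-c]chromen-2-one
Product: 15 2-[(3S,4S)-6-Ger-4-hydroxy-7-(triisopropylsilyloxy)chroman-3-yl]-N-methoxy-N-methylacetamide
Conditions: MeNH(OMe)·HCl, i-PrMgCl, THF, −20 → 0 °C; aq. NH4Cl
Reagents that add atoms: N,O-dimethylhydroxylamine hydrochloride, CNOC.Cl
Why: Aminolysis of the lactone by the chloromagnesium amide (Weinreb amide formation) is driven by the stable magnesium chelate; the crude hydroxy amide is carried on at once to forestall relactonisation.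

Step 10
Reactants: 15 2-[(3S,4S)-6-Ger-4-hydroxy-7-(triisopropylsilyloxy)chroman-3-yl]-N-methoxy-N-methylacetamide
Product: 16 2-Chr-N-methoxy-N-methylacetamide
Conditions: TESCl, imidazole, DMF, 0 °C
Reagents that add atoms: chlorotriethylsilane, CC[Si](Cl)(CC)CC
Why: Silylation of the secondary benzylic alcohol blocks relactonisation and gives a C4 ether that can later be cleaved in the presence of aryl TIPS ethers.

Step 11
Reactants: 16 2-Chr-N-methoxy-N-methylacetamide
Product: 17 1-Chr-but-3-en-2-one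
Conditions: CH2=CHMgBr, THF, −78 → 0 °C; inverse quench into cold aq. NH4Cl
Reagents that add atoms: vinylmagnesium bromide, C=C[Mg]Br
Why: Weinreb ketone synthesis, in which the chelated tetrahedral adduct releases the vinyl ketone only on quench; the inverse acidic quench keeps the liberated amine from adding to the enone.

Step 12
Reactants: 17 1-Chr-but-3-en-2-one
Product: 19 1-diazo-1-Chr-but-3-en-2-one, via trifluoroacetyl ketone 18 (not isolated)
Conditions: LiN(SiMe3)2, THF, −78 °C; CF3CO2CH2CF3; aq. NH4Cl; then MsN3, Et3N, H2O, MeCN, rt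
Reagents that add atoms: methanesulfonyl azide, CS(=O)(=O)N=[N+]=[N-]; 2,2,2-trifluoroethyl trifluoroacetate, O=C(OCC(F)(F)F)C(F)(F)F (its acyl group is carried by 18 only)
Why: Detrifluoroacetylative diazo transfer (Regitz type), in which the only enolisable position, the CH2 between C3 and the carbonyl, is trifluoroacetylated and the activated diketone exchanges the acyl group for the diazo group.

Step 13
Reactants: 20 chloroacetaldehyde dimethyl acetal
Product: 22 methoxyacetylene, via sodium methoxyacetylide 21 (not isolated)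
Conditions: NaNH2 (3 equiv), liq. NH3, −33 °C; cold sat. aq. NaCl; distillation into a cold trap
Reagents that add atoms: none
Why: Two successive amide-induced eliminations (methanol, then HCl) give the alkynyl ether as its sodium salt, the classical preparation of alkoxyacetylenes from chloroacetals.

Step 14
Reactants: 19 1-diazo-1-Chr-but-3-en-2-one; 22 methoxyacetylene
Product: 27 4-Chr-3-methoxyphenol, via vinylketene 23 (not isolated), via cyclobutenone 24 (not isolated), via dienylketene 25 (not isolated), via cyclohexadienone 26 (not isolated)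
Conditions: hν (365 nm LEDs or medium-pressure Hg lamp through Pyrex), 22 (5 equiv), ClCH2CH2Cl, sealed tube, rt; then 80 °C
Reagents that add atoms: none
Why: Direct irradiation expels N2 with 1,2-shift of the vinyl group (Wolff rearrangement) to vinylketene 23; its carbonyl carbon (future C4') is attacked by the nucleophilic CH terminus of the ynol ether while the ketene α-carbon (C1') bonds to the methoxy-bearing carbon (C2'), a [2+2] cycloaddition giving cyclobutenone 24. Warming opens 24 by 4π electrocyclic cleavage of its C4'–C1' bond to dienylketene 25, which closes ring B by thermal disrotatory 6π electrocyclisation (C4'–C5') to 26 and enolises to the phenol; this is the diazo ketone version of the Danheiser benzannulation. The polarity match of ketene and ynol ether fixes the regiochemistry (OMe ortho and OH para to C1'). No stereocentre is created, since the quaternary carbon of 24 is transient and C3 and C4 are spectators. The step needs the Wolff shift to outrun 1,2-hydrogen shift from C3–H; unsensitised photolysis, the good migratory aptitude of vinyl and a C3–H deactivated by two flanking C–O bonds should favour it. The excess electron-rich alkyne should outcompete the remote geranyl alkenes and the product phenol for the ketene.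

Step 15
Reactants: 27 4-Chr-3-methoxyphenol
Product: 28 (3S,4S)-6-Ger-3-[2-methoxy-4-(triisopropylsilyloxy)phenyl]-4-(triethylsilyloxy)-7-(triisopropylsilyloxy)chromane
Conditions: TIPSCl, imidazole, DMF, rt
Reagents that add atoms: chlorotriisopropylsilane, CC(C)[Si](Cl)(C(C)C)C(C)C
Why: Silylation of the unhindered 4'-phenol protects the electron-rich ring from the oxidant used two steps later.

Step 16
Reactants: 28 (3S,4S)-6-Ger-3-[2-methoxy-4-(triisopropylsilyloxy)phenyl]-4-(triethylsilyloxy)-7-(triisopropylsilyloxy)chromane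
Product: 29 (3S,4S)-6-Ger-3-[2-methoxy-4-(triisopropylsilyloxy)phenyl]-7-(triisopropylsilyloxy)chroman-4-ol
Conditions: PPTS (0.2 equiv), MeOH/CH2Cl2, 0 °C
Reagents that add atoms: none
Why: Mild acid-catalysed methanolysis should cleave the secondary alkyl TES ether much faster than the two bulky aryl TIPS ethers (selective silyl ether solvolysis).

Step 17
Reactants: 29 (3S,4S)-6-Ger-3-[2-methoxy-4-(triisopropylsilyloxy)phenyl]-7-(triisopropylsilyloxy)chroman-4-ol
Product: 30 (3S)-6-Ger-3-[2-methoxy-4-(triisopropylsilyloxy)phenyl]-7-(triisopropylsilyloxy)chroman-4-one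
Conditions: Dess–Martin periodinane, NaHCO3, CH2Cl2, 0 °C → rt
Reagents that add atoms: none
Why: Dess–Martin oxidation of the benzylic carbinol under buffered, base-free conditions should give the α-aryl ketone without enolisation, so C3 keeps the S configuration set in step 7.

Step 18
Reactants: 30 (3S)-6-Ger-3-[2-methoxy-4-(triisopropylsilyloxy)phenyl]-7-(triisopropylsilyloxy)chroman-4-one
Product: 31 (3S)-6-Ger-7-hydroxy-3-(4-hydroxy-2-methoxyphenyl)chroman-4-one
Conditions: Bu4NF, AcOH (1:1), THF, 0 °C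
Reagents that add atoms: none
Why: Acetic acid-buffered fluoride should cleave both aryl silyl ethers without the free base that would enolise and racemise C3 of the isoflavanone.

**Compound list**

1 | 4,6-dibromoresorcinol | Oc1cc(O)c(Br)cc1Br | starting material
2 | 1,5-dibromo-2,4-bis(methoxymethoxy)benzene | COCOc1cc(OCOC)c(Br)cc1Br | intermediate
3 | geranyl bromide, (2E)-1-bromo-3,7-dimethylocta-2,6-diene | BrC/C=C(\C)CCC=C(C)C | starting material
4 | [5-bromo-2,4-bis(methoxymethoxy)phenyl]lithium | [Li]c1cc(Br)c(OCOC)cc1OCOC | intermediate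
5 | 1-bromo-5-Ger-2,4-bis(methoxymethoxy)benzene | COCOc1cc(OCOC)c(C/C=C(\C)CCC=C(C)C)cc1Br | intermediate
6 | [5-Ger-2,4-bis(methoxymethoxy)phenyl]lithium | [Li]c1cc(C/C=C(\C)CCC=C(C)C)c(OCOC)cc1OCOC | intermediate
7 | 5-Ger-2,4-bis(methoxymethoxy)benzaldehyde | COCOc1cc(OCOC)c(C/C=C(\C)CCC=C(C)C)cc1C=O | intermediate
8 | 5-Ger-2,4-dihydroxybenzaldehyde | O=Cc1cc(C/C=C(\C)CCC=C(C)C)c(O)cc1O | intermediate
9 | 5-Ger-2-hydroxy-4-(triisopropylsilyloxy)benzaldehyde | O=Cc1cc(C/C=C(\C)CCC=C(C)C)c(O[Si](C(C)C)(C(C)C)C(C)C)cc1O | intermediate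
10 | methyl (2E)-4-bromobut-2-enoate | COC(=O)/C=C/CBr | starting material
11 | methyl (2E)-4-[2-formyl-4-Ger-5-(triisopropylsilyloxy)phenoxy]but-2-enoate | COC(=O)/C=C/COc1cc(O[Si](C(C)C)(C(C)C)C(C)C)c(C/C=C(\C)CCC=C(C)C)cc1C=O | intermediate
12 | methyl 2-[(3S)-6-Ger-4-oxo-7-(triisopropylsilyloxy)chroman-3-yl]acetate | COC(=O)C[C@H]1COc2cc(O[Si](C(C)C)(C(C)C)C(C)C)c(C/C=C(\C)CCC=C(C)C)cc2C1=O | intermediate
13 | lithium alkoxide of methyl 2-[(3S,4S)-6-Ger-4-hydroxy-7-(triisopropylsilyloxy)chroman-3-yl]acetate (3,4-cis) | COC(=O)C[C@H]1COc2cc(O[Si](C(C)C)(C(C)C)C(C)C)c(C/C=C(\C)CCC=C(C)C)cc2[C@H]1O[Li] | intermediate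
14 | (3aS,9bS)-8-Ger-7-(triisopropylsilyloxy)-3,3a,4,9b-tetrahydro-2H-furo[3,2-c]chromen-2-one (cis-fused lactone) | O=C1C[C@H]2COc3cc(O[Si](C(C)C)(C(C)C)C(C)C)c(C/C=C(\C)CCC=C(C)C)cc3[C@H]2O1 | intermediate
15 | 2-[(3S,4S)-6-Ger-4-hydroxy-7-(triisopropylsilyloxy)chroman-3-yl]-N-methoxy-N-methylacetamide (3,4-cis) | CON(C)C(=O)C[C@H]1COc2cc(O[Si](C(C)C)(C(C)C)C(C)C)c(C/C=C(\C)CCC=C(C)C)cc2[C@H]1O | intermediate
16 | 2-Chr-N-methoxy-N-methylacetamide | CON(C)C(=O)C[C@H]1COc2cc(O[Si](C(C)C)(C(C)C)C(C)C)c(C/C=C(\C)CCC=C(C)C)cc2[C@H]1O[Si](CC)(CC)CC | intermediate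
17 | 1-Chr-but-3-en-2-one | C=CC(=O)C[C@H]1COc2cc(O[Si](C(C)C)(C(C)C)C(C)C)c(C/C=C(\C)CCC=C(C)C)cc2[C@H]1O[Si](CC)(CC)CC | intermediate
18 | 3-Chr-1,1,1-trifluorohex-5-ene-2,4-dione (epimers at the chain carbon, enolised) | C=CC(=O)C(C(=O)C(F)(F)F)[C@H]1COc2cc(O[Si](C(C)C)(C(C)C)C(C)C)c(C/C=C(\C)CCC=C(C)C)cc2[C@H]1O[Si](CC)(CC)CC | intermediate
19 | 1-diazo-1-Chr-but-3-en-2-one | C=CC(=O)C(=[N+]=[N-])[C@H]1COc2cc(O[Si](C(C)C)(C(C)C)C(C)C)c(C/C=C(\C)CCC=C(C)C)cc2[C@H]1O[Si](CC)(CC)CC | intermediate
20 | chloroacetaldehyde dimethyl acetal (2-chloro-1,1-dimethoxyethane) | COC(CCl)OC | starting material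
21 | sodium methoxyacetylide | COC#C[Na] | intermediate
22 | methoxyacetylene | COC#C | intermediate
23 | 2-Chr-buta-1,3-dien-1-one (vinylketene) | C=CC(=C=O)[C@H]1COc2cc(O[Si](C(C)C)(C(C)C)C(C)C)c(C/C=C(\C)CCC=C(C)C)cc2[C@H]1O[Si](CC)(CC)CC | intermediate
24 | 4-Chr-3-methoxy-4-vinylcyclobut-2-en-1-one (either configuration at the ring quaternary carbon) | C=CC1(C(=O)C=C1OC)[C@H]1COc2cc(O[Si](C(C)C)(C(C)C)C(C)C)c(C/C=C(\C)CCC=C(C)C)cc2[C@H]1O[Si](CC)(CC)CC | intermediate
25 | 4-Chr-3-methoxyhexa-1,3,5-trien-1-one, ketenyl and vinyl groups cis on the central alkene (dienylketene) | O=C=C/C(OC)=C(\C=C)[C@H]1COc2cc(O[Si](C(C)C)(C(C)C)C(C)C)c(C/C=C(\C)CCC=C(C)C)cc2[C@H]1O[Si](CC)(CC)CC | intermediate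
26 | 4-Chr-3-methoxycyclohexa-2,4-dien-1-one | O=C1C=C(OC)C(=CC1)[C@H]1COc2cc(O[Si](C(C)C)(C(C)C)C(C)C)c(C/C=C(\C)CCC=C(C)C)cc2[C@H]1O[Si](CC)(CC)CC | intermediate
27 | 4-Chr-3-methoxyphenol, i.e. (3S,4S)-cis-isoflavan-4-ol with free 4'-OH, 7-O-TIPS and 4-O-TES | COc1cc(O)ccc1[C@H]1COc2cc(O[Si](C(C)C)(C(C)C)C(C)C)c(C/C=C(\C)CCC=C(C)C)cc2[C@H]1O[Si](CC)(CC)CC | intermediate
28 | (3S,4S)-6-Ger-3-[2-methoxy-4-(triisopropylsilyloxy)phenyl]-4-(triethylsilyloxy)-7-(triisopropylsilyloxy)chromane (3,4-cis) | COc1cc(O[Si](C(C)C)(C(C)C)C(C)C)ccc1[C@H]1COc2cc(O[Si](C(C)C)(C(C)C)C(C)C)c(C/C=C(\C)CCC=C(C)C)cc2[C@H]1O[Si](CC)(CC)CC | intermediate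
29 | (3S,4S)-6-Ger-3-[2-methoxy-4-(triisopropylsilyloxy)phenyl]-7-(triisopropylsilyloxy)chroman-4-ol (3,4-cis) | COc1cc(O[Si](C(C)C)(C(C)C)C(C)C)ccc1[C@H]1COc2cc(O[Si](C(C)C)(C(C)C)C(C)C)c(C/C=C(\C)CCC=C(C)C)cc2[C@H]1O | intermediate
30 | (3S)-6-Ger-3-[2-methoxy-4-(triisopropylsilyloxy)phenyl]-7-(triisopropylsilyloxy)chroman-4-one | COc1cc(O[Si](C(C)C)(C(C)C)C(C)C)ccc1[C@H]1COc2cc(O[Si](C(C)C)(C(C)C)C(C)C)c(C/C=C(\C)CCC=C(C)C)cc2C1=O | intermediate
31 | (3S)-6-Ger-7-hydroxy-3-(4-hydroxy-2-methoxyphenyl)chroman-4-one | COc1cc(O)ccc1[C@H]1COc2cc(O)c(C/C=C(\C)CCC=C(C)C)cc2C1=O | target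

**Count and risks**

Total step count: 18. Longest linear sequence: 17 steps (steps 1–12 and 14–18); step 13 is a one-step side branch.

Steps most likely to fail:

1. Step 14. The excited diazo ketone may lose N2 by 1,2-hydrogen shift from C3–H instead of vinyl migration, which would give a conjugated enone and erase C3. Capture of the vinylketene by the volatile alkyne may also be too slow to compete with ketene self-reaction. Fallback: ring B is attached preformed and the stereocentres are set by dynamic kinetic resolution.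
   - Aldehyde 9 is treated with CH2=CHMgBr (2.2 equiv, THF, −78 °C) to give 1-[5-Ger-2-hydroxy-4-(triisopropylsilyloxy)phenyl]prop-2-en-1-ol F1.
   - MnO2 in CH2Cl2 oxidises F1 to the aryl vinyl ketone F2, which is not isolated and should close by oxa-Michael addition of the ortho phenol to 6-Ger-7-(triisopropylsilyloxy)chroman-4-one F3.
   - Commercial 4-bromo-3-methoxyphenol is silylated (TIPSCl, imidazole) to (4-bromo-3-methoxyphenoxy)triisopropylsilane F4.
   - Palladium-catalysed ketone α-arylation of F3 with F4 (Pd(OAc)2, P(t-Bu)3, NaOt-Bu, toluene, 60 °C) gives the racemic isoflavanone F5.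
   - Transfer hydrogenation of F5 with RuCl(p-cymene)[(S,S)-TsDPEN] in HCO2H/Et3N, during which C3 epimerises, should deliver the cis (3S,4S) carbinol.
   - The fallback sets out from 9 and comes back at 29; steps 17 and 18 follow unchanged.

2. Step 12. Once the lithium enolate forms, conjugate addition to the unsubstituted vinyl ketone and anionic oligomerisation may consume 17 before C-acylation. Fallback: the strong base is avoided.
   - Enone 17 is converted by soft enolisation (Et3SiOTf, Et3N, CH2Cl2, −78 °C) into 1-Chr-2-(triethylsilyloxy)buta-1,3-diene F6.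
   - F6 is C-acylated with (CF3CO)2O at −78 °C (Mukaiyama-type acylation of a silyl enol ether) to give trifluoroacetyl ketone 18.
   - 18 is carried through the MsN3/Et3N diazo transfer as before.
   - The fallback sets out from 17 and comes back at 18, hence at 19.

3. Step 16. Acid may ionise the C4–O bond, since the benzylic cation is stabilised by the ortho ring oxygen and the para silyloxy group. Exchange with methanol or loss of a proton toward C3 would follow, and the latter would erase the stereocentre. Fallback: acid is avoided altogether.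
   - Phenol 27 is desilylated globally with Bu4NF (THF, 0 °C) to (3S,4S)-6-Ger-3-(4-hydroxy-2-methoxyphenyl)chromane-4,7-diol F7.
   - F7 is silylated with TIPSCl (2.2 equiv) and imidazole in DMF at 0 °C; the two phenols should react far faster than the hindered secondary carbinol.
   - The fallback sets out from 27, replaces steps 15 and 16, and comes back at 29.

Further compounds
F1 | step 14 | 1-[5-Ger-2-hydroxy-4-(triisopropylsilyloxy)phenyl]prop-2-en-1-ol | C=CC(O)c1cc(C/C=C(\C)CCC=C(C)C)c(O[Si](C(C)C)(C(C)C)C(C)C)cc1O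
F2 | step 14 | 1-[5-Ger-2-hydroxy-4-(triisopropylsilyloxy)phenyl]prop-2-en-1-one | C=CC(=O)c1cc(C/C=C(\C)CCC=C(C)C)c(O[Si](C(C)C)(C(C)C)C(C)C)cc1O
F3 | step 14 | 6-Ger-7-(triisopropylsilyloxy)chroman-4-one | O=C1CCOc2cc(O[Si](C(C)C)(C(C)C)C(C)C)c(C/C=C(\C)CCC=C(C)C)cc21
F4 | step 14 | (4-bromo-3-methoxyphenoxy)triisopropylsilane | COc1cc(O[Si](C(C)C)(C(C)C)C(C)C)ccc1Br
F5 | step 14 | racemic 6-Ger-3-[2-methoxy-4-(triisopropylsilyloxy)phenyl]-7-(triisopropylsilyloxy)chroman-4-one | COc1cc(O[Si](C(C)C)(C(C)C)C(C)C)ccc1C1COc2cc(O[Si](C(C)C)(C(C)C)C(C)C)c(C/C=C(\C)CCC=C(C)C)cc2C1=O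
F6 | step 12 | 1-Chr-2-(triethylsilyloxy)buta-1,3-diene | C=CC(O[Si](CC)(CC)CC)=C[C@H]1COc2cc(O[Si](C(C)C)(C(C)C)C(C)C)c(C/C=C(\C)CCC=C(C)C)cc2[C@H]1O[Si](CC)(CC)CC
F7 | step 16 | (3S,4S)-6-Ger-3-(4-hydroxy-2-methoxyphenyl)chromane-4,7-diol (3,4-cis) | COc1cc(O)ccc1[C@H]1COc2cc(O)c(C/C=C(\C)CCC=C(C)C)cc2[C@H]1O
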